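**Late rates.** Late in both earlier runs intermediate fell while product climbed. So I divided the product gained between the last two readings by the mean intermediate over that span. This gave a first-order constant k of 0.195 /d in east at 24 °C and 0.550 /d in north-west at 32 °C. An Arrhenius line through both gave 97.7 kJ/mol, hence 0.114 /d at 20 °C and 0.801 /d at 35 °C.

| setting | east | north-west | noon | midnight | dusk |
|---|---|---|---|---|---|
| solid substrate | 11 mM | 11 mM | 11 mM | 11 mM | 11 mM |
| partner | 0.34 equiv | 0.75 equiv | 0.500 equiv | 0.500 equiv | 0.500 equiv |
| temperature | 24 °C | 32 °C | 20 °C |  | 35 °C |
| remark | run made earlier | run made earlier |  | at 35 °C until 30 h, from then on at 20 °C |  |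
| time |  |  | 6.0 d | 6.0 d | 6.0 d |

| run | time / d | intermediate / % | product / % |
|---|---|---|---|
| east | 0.500 | 6.6 | 0.2 |
| east | 1.25 | 12.3 | 2.0 |
| east | 2.50 | 13.8 | 5.1 |
| east | 4.00 | 12.7 | 9.0 |
| east | 6.00 | 9.6 | 13.6 |
| east | 8.00 | 6.8 | 16.8 |
| north-west | 0.333 | 4.9 | 0.2 |
| north-west | 0.625 | 8.2 | 2.2 |
| north-west | 0.833 | 9.6 | 3.2 |
| north-west | 1.25 | 11.5 | 5.4 |
| north-west | 2.00 | 11.9 | 10.8 |
| north-west | 4.00 | 7.0 | 21.2 |

(readings scatter by 0.3 percentage points)

- as a solid, counted per litre of solution: solid substrate
- at the start none of the solid substrate is in solution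
- what has only dissolved of solid substrate counts as not reacted

- the flask with the highest amount of intermediate, in percent of the solid substrate charged ("all alike" if they lie within 1.5 percentage points) (noon / midnight / dusk / all alike)
- final intermediate, as a percentage of the solid substrate charged, in noon
- final intermediate, as a percentage of the solid substrate charged, in midnight
- final intermediate, as a percentage of the solid substrate charged, in dusk

**One number.** For noon, k times the time came to 0.683. This is the dose N, k summed over a flask's time, and e^−N is the share of intermediate that survives without being replaced. Midnight came to 1.54 and dusk to 4.80, so my reckoned survival share was 0.505 in noon against 0.00823 in dusk. Noon had the lowest dose, so I ranked noon first, then midnight, then dusk.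

**Partner balance.** Partner is charged at 0.34 equiv to 0.75 equiv across these flasks, which makes it the limiting reagent by charge, and N does not count it. At their last readings, intermediate plus product stood at 23.6% in east from 0.34 equiv, and at 28.2% in north-west from 0.75 equiv. One number therefore gave me the ranking but not the amounts formed.

**The forecast.** It said noon, with 21.5% in noon, 13% in midnight and 0.7% in dusk, and held that “Partner is therefore being lost in parallel”.

**The result.** The flasks gave 21.7% in noon, 12.9% in midnight and 0.684% in dusk, so noon held the most, in the order of N. Noon's intermediate was falling by then: at 6.00 d it was made at 0.159 times the rate at which it was used up, each step taken net.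

    starting material + partner ⇌ intermediate (K = 75.0 /M, k = 0.0470 /M/s, Ea = 45.0 kJ/mol, ΔH = −81.0 kJ/mol)
    intermediate ⇌ product + released group (K = 0.0200 M, k = 1.00 × 10⁻⁵ /s, Ea = 100 kJ/mol, ΔH = −20.0 kJ/mol)
    released group → by-product carried off (k = 1.70 × 10⁻⁵ /s, Ea = 112 kJ/mol)
    solid substrate ⇌ starting material, rate k4*(cs4 - [starting material]) while solid is left; crystals form when [starting material] > cs4 (solubility = 8.00 mM, k = 7.00 × 10⁻⁶ /s)
    partner → decomposed reagent (k = 5.10 × 10⁻⁶ /s, Ea = 117 kJ/mol)
    (constants at 35 °C)

**Hotter neighbour.** The noon flask run at 45 °C has a dose of 15.9, far above dusk's. It ended with 0% intermediate and 0% partner left, with 3.47% product and 5.12 mM decomposed reagent from 5.50 mM of partner charged.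

Readings and results were generated by integration for substances that don't exist; noise was put on by code.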